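**Remark on the chemistry.** The SMILES fixes C2 as R (priorities O1 > C1' > C3 > H), the mirror image of the 2S series usual for natural flavanones; the route is built for this enantiomer. In names, "prenyl" = 3-methylbut-2-en-1-yl and "Ar" = 3,5-diprenyl-4-(triisopropylsilyloxy)phenyl.

## Analysis of the target

The target is a flavanone. Ring A is a 1,3,5-trioxygenated benzene (C4a–C8a), ring C is a dihydropyranone (O1, C2, C3, C4) fused to it at C4a–C8a, and ring B is a 2,6-diprenylphenol attached to C2. The only stereocentre is C2 (R). It is benzylic, bonded to O1 and β to the C4 ketone, so base can open ring C by β-elimination (to the 2'-hydroxychalcone, or through a quinone methide once the 4'-phenol is free) and strong acid can ionise the C2–O1 bond. The three prenyl groups each sit ortho to a phenol; they rule out hydrogenation, ozonolysis and strong acid, which would close chromans. The hard regiochemical point is the ring A prenyl: it must be at C6, between the C5 and C7 oxygens, and not at the equally activated C8. Electrophilic prenylation of a 5,7-dioxygenated ring and cyclisation of a symmetrically hydroxylated chalcone both fail to separate these positions. The strategy rests on the substitution pattern of ring A itself: C5 (OH), C6 (prenyl) and C7 (O) are contiguous, C8 carries hydrogen, and C4a=C8a is shared with ring C. This is the pattern produced when a vinylketene (supplying C5, C8, C8a, C4a) combines with a 1-siloxyalkyne (supplying C6 with its prenyl and C7 with its oxygen). Ring A can therefore be built last, on a chiral dihydropyranone that already carries C2, with the prenyl group placed by the polarity of the alkyne.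

## Retrosynthetic reasoning

**Target 22 to 21.** The two O–Si bonds at O7 and O4' are cut. Silyl ethers are chosen because they fall to buffered fluoride, which spares the prenyl/phenol pairs (acid-sensitive) and C2 (base-sensitive). The forward step must only avoid free phenoxide.

**21 to 14 and 18.** Ring A is cut at C5–C6, C7–C8 and C4a–C5. This leaves diazoketone 14, whose diazo group is the precursor of vinylketene 19, and siloxyalkyne 18. Cutting here rather than in ring C keeps C2 out of the ring-forming event. It also turns the C6/C8 problem into the regiochemistry of a ketene–ynol ether addition, which is dictated by the polarisation of 18. The forward reaction has to generate 19 photochemically, add 18 across the ketene C=C to give cyclobutenone 20, and then open and re-close 20 to the phenol.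

**18 to 16 and 15.** The C≡C–O unit is traced to the ester carbonyl of 16. One carbon is inserted by a dihalomethyl carbenoid and the resulting ynolate 17 is silylated on oxygen. The prenyl group is already present in acid 15, so no allylation of an alkyne is needed.

**14 to 12 and 11.** The C8–C(acyl) bond is cut: the diazo carbon comes from a one-carbon diazoalkane that is acylated by activated acid 12 (through anhydride 13). The acid is stored as allyl ester 11, not as a simple alkyl ester, because the allyl group can be removed by palladium under neutral conditions. Saponification would expose C6 and C2 of the vinylogous ester to aqueous base.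

**11 to 7 and 8.** The pyranone is opened at O1–C6 (hemiketal formation and dehydration) and at C5–C6 (crossed Claisen condensation). This gives methyl ketone 7 and diallyl oxalate 8; the open-chain diketo esters are 9 and 10. The carbinol C–O bond of 7 becomes C2–O1 without being broken, so the configuration is carried through.

**7 to 6, then 4 and 5.** The C2–C3 bond is cut as a direct aldol addition of acetone 5 to aldehyde 4. This is the only stereogenic step; an L-proline-derived amide sets C2 by catalyst control. The secondary alcohol of 6 is masked as its trimethylsilyl ether 7 for the Claisen step.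

**4 to 3, then 1 and 2.** The silyl ether is removed and the two aryl–prenyl bonds are cut, leading to 4-hydroxybenzaldehyde 1 and prenyl bromide 2. The para position is blocked by the formyl group, so C-alkylation can only occur at the two ortho positions.

## Alternatives that were turned down

**Alternative 1:** Ring C is cut at C4a–C4, C4–C3 and O1–C2. In the forward sense 2-iodo-3,5-bis(methoxymethoxy)-4-prenylphenol A2, the ring B alkyne 5-ethynyl-2-(methoxymethoxy)-1,3-diprenylbenzene A3 and one carbonyl carbon are joined by PdCl2(PPh3)2 (divalent palladium) in a carbonylative coupling. The resulting ynone cyclises 6-endo to 5,7,4'-tris(methoxymethoxy)-6,3',5'-triprenylflavone A1.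
- For it: it is highly convergent and forms three bonds in one operation. Its regiochemistry is as secure as in the chosen route, because the phenol before iodination is mirror-symmetric and only one mono-iodide A2 can form. It is also shorter up to the tricyclic skeleton and needs no photochemistry, so on convergence and step count it is the stronger plan.
- Against it: A1 is a flavone, so C2 is still sp2. The stereocentre would have to be made afterwards by enantioselective 1,4-reduction of a 2-arylchromone carrying three trisubstituted alkenes. Hydrogenation catalysts do not distinguish the prenyl groups reliably, hydride reagents tend to reduce C4 as well, and 5-exo closure to an aurone competes in the annulation. The methoxymethyl ethers must then leave under acid next to prenyl groups and a labile C2.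
- In comparison: the chosen route sets C2 first by a well-understood aldol reaction, never makes it planar again, and ends with a fluoride deprotection.

**Alternative 2:** The C3=C4 bond of the enol silane is cut. The diene tert-butyl-[1-[6-[(1R)-1-[4-(methoxymethoxy)-3,5-diprenylphenyl]prop-2-enoxy]-2,4-bis(methoxymethoxy)-3-prenylphenyl]ethenoxy]dimethylsilane A5 would be closed by the second-generation Grubbs catalyst to the 4-silyloxy-2H-chromene A4, which is then hydrolysed to the ketone.
- For it: C2 is set before ring closure, the ring-forming step is neutral, and ring A is bought as an aromatic piece.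
- Against it: A5 holds five alkenes. The three prenyl groups can enter cross-metathesis, and the reacting partner is a 1,1-disubstituted electron-rich enol ether twisted between two ortho substituents, which is among the slowest metathesis substrates. Making A5 needs a 2-hydroxyacetophenone in which the C6/C8 question is already answered, so the regiochemical problem is moved, not solved. It also needs a stereospecific O-alkylation with a 1-arylallyl electrophile that is prone to ionisation and allylic transposition. In A4, C2 is an allylic, benzylic ether that can ionise towards a flavylium ion during acidic removal of the methoxymethyl groups.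
- In comparison: step counts are similar, but the chosen route has no competition between alkenes and solves the C6 placement in the ring-forming step itself.

**Alternative 3:** The C2–C3 bond is cut. The aryl diazomethyl ketone 2-diazo-1-[2,4-bis(tert-butyldimethylsilyloxy)-6-[[4-(tert-butyldimethylsilyloxy)-3,5-diprenylphenyl]methoxy]-3-prenylphenyl]ethanone A7 would be decomposed by Rh2(S-PTTL)4 (divalent rhodium). The carbenoid at C3 inserts into one enantiotopic benzylic C–H bond to give (R)-5,7,4'-tris(tert-butyldimethylsilyloxy)-6,3',5'-triprenylflavanone A6.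
- For it: it is the most direct plan. One catalytic step closes ring C and creates C2 at the very end, so there is no opportunity for erosion, and the silyl ethers allow the same mild end game. On step economy it is stronger than the chosen route.
- Against it: the carbenoid is of the acceptor-only type, for which enantiocontrol in C–H insertion is modest. The ether oxygen lies one atom closer than the C–H bond, so oxonium ylide formation and 1,2-benzyl shift to a 2-benzylbenzofuranone is the expected competitor of the six-membered insertion. The three prenyl alkenes are open to cyclopropanation. A7 again presupposes a ring A ketone with the prenyl group already correctly placed between two differentiated oxygens.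
- In comparison: the chosen route is longer, but C2 comes from a reliable catalytic aldol reaction and the regiochemistry of ring A is decided by the mechanism of the key step.

Key step: step 10

## Route

**Step 1**
Reactants: 1 4-hydroxybenzaldehyde; 2 prenyl bromide (1-bromo-3-methylbut-2-ene)
Product: 3 4-hydroxy-3,5-diprenylbenzaldehyde
Conditions: 2 (2.2 equiv), 10% aq. KOH, rt; chromatography
Reagents that add atoms: none
Why: C-alkylation of an ambident phenoxide in water, where hydrogen bonding shields oxygen and the blocked para position leaves only the two ortho carbons; the diprenyl phenol should be separable from mono-C- and O-alkylated material, and the mono-prenyl fraction can be resubmitted.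

**Step 2**
Reactants: 3 4-hydroxy-3,5-diprenylbenzaldehyde
Product: 4 3,5-diprenyl-4-(triisopropylsilyloxy)benzaldehyde
Conditions: i-Pr3SiOTf, 2,6-lutidine, CH2Cl2, 0 °C to rt
Reagents that add atoms: triisopropylsilyl trifluoromethanesulfonate, CC(C)[Si](OS(=O)(=O)C(F)(F)F)(C(C)C)C(C)C
Why: O-silylation with a silyl triflate reaches even a 2,6-disubstituted phenol; the hindered aryl silyl ether should withstand the amide base, carboxylate and diazoalkane of later steps and is cleaved by fluoride at the end.

**Step 3**
Reactants: 4 3,5-diprenyl-4-(triisopropylsilyloxy)benzaldehyde; 5 acetone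
Product: 6 (R)-4-hydroxy-4-Ar-butan-2-one
Conditions: (S)-N-[(S)-1-hydroxy-4-methyl-1,1-diphenylpentan-2-yl]pyrrolidine-2-carboxamide (10 mol%), acetone (solvent), −25 °C
Reagents that add atoms: none
Why: Enamine-catalysed direct aldol addition; the L-proline-derived enamine of acetone is expected to attack the Re face of the hydrogen-bonded aldehyde and so set C2 as R. The two ortho prenyl groups twist the O–Si bond out of the ring plane, so the aldehyde should be less deactivated than an ordinary para-alkoxybenzaldehyde.

**Step 4**
Reactants: 6 (R)-4-hydroxy-4-Ar-butan-2-one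
Product: 7 (R)-4-Ar-4-(trimethylsilyloxy)butan-2-one
Conditions: Me3SiCl, imidazole, CH2Cl2, 0 °C
Reagents that add atoms: chlorotrimethylsilane, C[Si](C)(C)Cl
Why: Standard O-silylation; masking the alcohol prevents alkoxide-driven retro-aldol cleavage and O-acylation in the Claisen step, and the labile trimethylsilyl group leaves again under the mild acid of step 5.

**Step 5**
Reactants: 7 (R)-4-Ar-4-(trimethylsilyloxy)butan-2-one; 8 diallyl oxalate
Product: 11 allyl (R)-2-Ar-4-oxo-2,3-dihydro-4H-pyran-6-carboxylate, via silylated diketo ester 9 (not isolated), via hydroxy diketo ester 10 (not isolated)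
Conditions: LiN(SiMe3)2, THF, −78 °C; 8, −78 to 0 °C; aq. NH4Cl; then p-TsOH·H2O (cat.), CH2Cl2, 0 °C to rt
Reagents that add atoms: none
Why: Kinetic deprotonation at the methyl group and crossed Claisen condensation with the non-enolisable oxalate join the carbons that become C4a and C8a. Mild acid then frees the alcohol, which adds 6-exo-trig to the keto group next to the ester and loses water by β-elimination to give the vinylogous ester. The carbinol C–O bond is never broken, so C2 should keep its configuration as long as the acid stays catalytic.

**Step 6**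
Reactants: 11 allyl (R)-2-Ar-4-oxo-2,3-dihydro-4H-pyran-6-carboxylate
Product: 12 (R)-2-Ar-4-oxo-2,3-dihydro-4H-pyran-6-carboxylic acid
Conditions: Pd(PPh3)4 (5 mol%), PPh3, potassium 2-ethylhexanoate, CH2Cl2–EtOAc, rt; then cold dilute HCl
Reagents that add atoms: none
Why: Zerovalent palladium ionises the allyl ester to a π-allyl complex that is captured by the carboxylate salt. This neutral de-allylation is used in place of saponification because aqueous base could add at C6 or open ring C by β-elimination at C2; the prenyl groups are not allylic electrophiles and should stay untouched.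

**Step 7**
Reactants: 12 (R)-2-Ar-4-oxo-2,3-dihydro-4H-pyran-6-carboxylic acid
Product: 14 (R)-6-(diazoacetyl)-2-Ar-2,3-dihydro-4H-pyran-4-one, via mixed isobutyl carbonic anhydride 13 (not isolated)
Conditions: i-BuOCOCl, N-methylmorpholine, THF, −15 °C; then CH2N2, Et2O, −15 to 0 °C
Reagents that add atoms: diazomethane, C=[N+]=[N-]
Why: Arndt–Eistert-type acylation of diazomethane by a mixed carbonic anhydride, which is formed without hydrogen chloride that would add to the prenyl alkenes. Acylation at low temperature should outrun 1,3-dipolar addition to the trisubstituted push–pull C5=C6 bond; the diazoalkane carbon becomes C8.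

**Step 8**
Reactants: 15 4-methylpent-3-enoic acid
Product: 16 ethyl 4-methylpent-3-enoate
Conditions: EtI, K2CO3, DMF, rt
Reagents that add atoms: iodoethane, CCI
Why: SN2 O-alkylation of the carboxylate; acid-free conditions avoid lactonisation to the γ,γ-dimethyl butyrolactone and migration of the double bond into conjugation.

**Step 9**
Reactants: 16 ethyl 4-methylpent-3-enoate
Product: 18 5-methyl-1-(triisopropylsilyloxy)hex-4-en-1-yne, via lithium ynolate 17 (not isolated)
Conditions: CH2Br2, lithium 2,2,6,6-tetramethylpiperidide, THF, −78 °C; LiN(SiMe3)2; n-BuLi, −78 to 0 °C; then i-Pr3SiCl, −78 °C to rt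
Reagents that add atoms: dibromomethane, BrCBr; chlorotriisopropylsilane, CC(C)[Si](Cl)(C(C)C)C(C)C
Why: Kowalski ester homologation: the dibromomethyl carbenoid adds to the ester, the derived dibromo enolate undergoes bromine–lithium exchange and 1,2-shift of the alkyl group to give ynolate 17, and a bulky silyl chloride traps it on oxygen.

**Step 10**
Reactants: 14 (R)-6-(diazoacetyl)-2-Ar-2,3-dihydro-4H-pyran-4-one; 18 5-methyl-1-(triisopropylsilyloxy)hex-4-en-1-yne
Product: 21 (R)-5-hydroxy-6-prenyl-7-(triisopropylsilyloxy)-2-Ar-chroman-4-one, via vinylketene 19 (not isolated), via vinylcyclobutenone 20 (not isolated)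
Conditions: 18 (2 equiv), hν (365 nm LED), degassed ClCH2CH2Cl, 20 °C; then 80 °C in the dark
Reagents that add atoms: none
Why: Light expels dinitrogen from 14 and the pyranone carbon migrates to the carbene centre (Wolff rearrangement), giving vinylketene 19 whose C=C bond is the future C4a=C8a bond. The polarised siloxyalkyne adds [2+2] across the ketene C=C: its nucleophilic prenyl-bearing carbon bonds to the ketene carbonyl carbon (C5–C6) and its oxygen-bearing carbon to the former diazo carbon (C7–C8), giving cyclobutenone 20. Warming opens 20 by four-electron electrocyclic cleavage to a dienylketene, which closes ring A by six-electron electrocyclisation (C4a–C5) and tautomerises to the phenol. The closest known reaction is the diazoketone form of the Danheiser benzannulation with siloxyalkynes, which gives resorcinol monosilyl ethers, also from cycloalkenyl diazoketones. No stereocentre is formed in 21 (the sp3 carbon of 20 is lost on aromatisation) and C2 is not involved under these neutral conditions. The required regioselectivity, prenyl at C6 and not C8, follows from the ynol ether polarisation; the ketene should prefer the electron-rich alkyne to the unactivated prenyl alkenes. In 19 the ketene and the C4 carbonyl are trans across C5=C6, so closure to a 2-pyranone is geometrically excluded. The long wavelength addresses only the diazoketone band and spares the aryl and enone absorptions, and the chelated 5-hydroxyl of 21 should be a poor trap for remaining ketene.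

**Step 11**
Reactants: 21 (R)-5-hydroxy-6-prenyl-7-(triisopropylsilyloxy)-2-Ar-chroman-4-one
Product: 22 (R)-5,7-dihydroxy-2-(4-hydroxy-3,5-diprenylphenyl)-6-prenylchroman-4-one (target)
Conditions: Bu4NF, AcOH (1:1), THF, 0 °C to rt
Reagents that add atoms: none
Why: Fluoride cleaves both aryl silyl ethers; the acetic acid buffer keeps the phenols protonated, so neither β-elimination to the chalcone nor quinone-methide formation from a 4'-phenoxide should racemise C2, and no acid strong enough to cyclise prenyl groups onto the neighbouring phenols is present.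

## Compound list

1 | 4-hydroxybenzaldehyde | O=Cc1ccc(O)cc1 | starting material
2 | prenyl bromide | CC(C)=CCBr | starting material
3 | 4-hydroxy-3,5-diprenylbenzaldehyde | CC(C)=CCc1cc(C=O)cc(CC=C(C)C)c1O | intermediate
4 | 3,5-diprenyl-4-(triisopropylsilyloxy)benzaldehyde | CC(C)=CCc1cc(C=O)cc(CC=C(C)C)c1O[Si](C(C)C)(C(C)C)C(C)C | intermediate
5 | acetone | CC(C)=O | starting material
6 | (R)-4-hydroxy-4-Ar-butan-2-one | CC(C)=CCc1cc([C@H](O)CC(C)=O)cc(CC=C(C)C)c1O[Si](C(C)C)(C(C)C)C(C)C | intermediate
7 | (R)-4-Ar-4-(trimethylsilyloxy)butan-2-one | CC(C)=CCc1cc([C@H](O[Si](C)(C)C)CC(C)=O)cc(CC=C(C)C)c1O[Si](C(C)C)(C(C)C)C(C)C | intermediate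
8 | diallyl oxalate | C=CCOC(=O)C(=O)OCC=C | starting material
9 | allyl (R)-6-Ar-2,4-dioxo-6-(trimethylsilyloxy)hexanoate (drawn as the diketo tautomer) | CC(C)=CCc1cc([C@H](O[Si](C)(C)C)CC(=O)CC(=O)C(=O)OCC=C)cc(CC=C(C)C)c1O[Si](C(C)C)(C(C)C)C(C)C | intermediate
10 | allyl (R)-6-Ar-6-hydroxy-2,4-dioxohexanoate (drawn as the diketo tautomer) | CC(C)=CCc1cc([C@H](O)CC(=O)CC(=O)C(=O)OCC=C)cc(CC=C(C)C)c1O[Si](C(C)C)(C(C)C)C(C)C | intermediate
11 | allyl (R)-2-Ar-4-oxo-2,3-dihydro-4H-pyran-6-carboxylate | CC(C)=CCc1cc([C@H]2CC(=O)C=C(C(=O)OCC=C)O2)cc(CC=C(C)C)c1O[Si](C(C)C)(C(C)C)C(C)C | intermediate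
12 | (R)-2-Ar-4-oxo-2,3-dihydro-4H-pyran-6-carboxylic acid | CC(C)=CCc1cc([C@H]2CC(=O)C=C(C(=O)O)O2)cc(CC=C(C)C)c1O[Si](C(C)C)(C(C)C)C(C)C | intermediate
13 | mixed anhydride of 12 with isobutyl carbonic acid | CC(C)=CCc1cc([C@H]2CC(=O)C=C(C(=O)OC(=O)OCC(C)C)O2)cc(CC=C(C)C)c1O[Si](C(C)C)(C(C)C)C(C)C | intermediate
14 | (R)-6-(diazoacetyl)-2-Ar-2,3-dihydro-4H-pyran-4-one | CC(C)=CCc1cc([C@H]2CC(=O)C=C(C(=O)C=[N+]=[N-])O2)cc(CC=C(C)C)c1O[Si](C(C)C)(C(C)C)C(C)C | intermediate
15 | 4-methylpent-3-enoic acid | CC(C)=CCC(=O)O | starting material
16 | ethyl 4-methylpent-3-enoate | CCOC(=O)CC=C(C)C | intermediate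
17 | lithium 5-methylhex-4-en-1-yn-1-olate | [Li+].[O-]C#CCC=C(C)C | intermediate
18 | 5-methyl-1-(triisopropylsilyloxy)hex-4-en-1-yne | CC(C)=CCC#CO[Si](C(C)C)(C(C)C)C(C)C | intermediate
19 | (R)-6-(2-oxoethenyl)-2-Ar-2,3-dihydro-4H-pyran-4-one (vinylketene) | CC(C)=CCc1cc([C@H]2CC(=O)C=C(C=C=O)O2)cc(CC=C(C)C)c1O[Si](C(C)C)(C(C)C)C(C)C | intermediate
20 | (2R)-2-Ar-6-[4-oxo-3-prenyl-2-(triisopropylsilyloxy)cyclobut-2-en-1-yl]-2,3-dihydro-4H-pyran-4-one (both epimers at the cyclobutenone carbon) | CC(C)=CCc1cc([C@H]2CC(=O)C=C(C3C(=O)C(CC=C(C)C)=C3O[Si](C(C)C)(C(C)C)C(C)C)O2)cc(CC=C(C)C)c1O[Si](C(C)C)(C(C)C)C(C)C | intermediate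
21 | (R)-5-hydroxy-6-prenyl-7-(triisopropylsilyloxy)-2-Ar-chroman-4-one | CC(C)=CCc1cc([C@H]2CC(=O)c3c(cc(O[Si](C(C)C)(C(C)C)C(C)C)c(CC=C(C)C)c3O)O2)cc(CC=C(C)C)c1O[Si](C(C)C)(C(C)C)C(C)C | intermediate
22 | (R)-5,7-dihydroxy-2-(4-hydroxy-3,5-diprenylphenyl)-6-prenylchroman-4-one | CC(C)=CCc1cc([C@H]2CC(=O)c3c(cc(O)c(CC=C(C)C)c3O)O2)cc(CC=C(C)C)c1O | target

## Step count and least certain steps

Total: 11 steps. Longest linear sequence: 9 steps (1–7, 10, 11); steps 8 and 9 form the two-step side branch to 18.

**Step 10 (key step).**
- What may go wrong: the push–pull vinylketene 19 may be captured too slowly by 18, so that ketene dimerisation, acylation of the product phenol or secondary photochemistry of the ene-dione chromophore takes over. Cyclobutenone 20 may also fail to open cleanly.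
- Fallback (from 14, returning at 21): ring A would be built by the ionic benzannulation of a silylketene with an ynolate, run in the dark. i-Pr3SiOTf and i-Pr2NEt should silylate the diazo carbon to give (R)-6-[diazo(triisopropylsilyl)acetyl]-2-Ar-2,3-dihydro-4H-pyran-4-one F1. Irradiation without alkyne should give the stable, non-dimerising silylketene (R)-2-Ar-6-[2-oxo-1-(triisopropylsilyl)ethenyl]-2,3-dihydro-4H-pyran-4-one F2. F2 would be added at −78 °C to lithium ynolate 17, made as in step 9 but without the silyl chloride. The ynolate carbon should acylate the ketene (C6–C7), the new dienylketene should close by six-electron electrocyclisation (C4a–C5), and a 1,3-shift of silicon from C8 to O7 should deliver 21 after aqueous work-up. The ynolate is basic, so the temperature must stay low to protect C2.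

**Step 7.**
- What may go wrong: 1,3-dipolar addition of diazomethane to the doubly activated C5=C6 bond, or attack at the carbonate carbonyl of 13, may compete with acylation.
- Fallback (from 12, returning at 14): no free diazoalkane would meet the enone. 1-Chloro-N,N,2-trimethylprop-1-en-1-amine should give the acid chloride (R)-2-Ar-4-oxo-2,3-dihydro-4H-pyran-6-carbonyl chloride F3 without hydrogen chloride. Me2Zn with catalytic Pd(PPh3)4 (Negishi acylation) should convert it into (R)-6-acetyl-2-Ar-2,3-dihydro-4H-pyran-4-one F4. Enolisation of the more acidic acetyl group with LiN(SiMe3)2 at −78 °C and trapping with 2,2,2-trifluoroethyl trifluoroacetate should give (R)-2-Ar-6-(4,4,4-trifluoro-3-oxobutanoyl)-2,3-dihydro-4H-pyran-4-one F5. Methanesulfonyl azide and Et3N in wet MeCN should then transfer the diazo group with loss of the trifluoroacetyl group to give 14.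

**Step 3.**
- What may go wrong: slow addition to a hindered, still fairly electron-rich aldehyde, with erosion of enantiomeric purity through retro-aldol equilibration or loss through dehydration to the enone.
- Fallback (from 4, returning at 6): (+)-B-allyldiisopinocampheylborane (from (−)-α-pinene) in Et2O at −78 °C, followed by oxidative work-up, should deliver allyl to the Re face and give (R)-1-Ar-but-3-en-1-ol F6. Wacker oxidation of the terminal alkene (PdCl2, CuCl, O2, DMF–H2O), to which the trisubstituted prenyl alkenes should be inert, would give 6.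

**Step 9.**
- What may go wrong: deprotonation of the doubly activated CH2 of the β,γ-unsaturated ester by the carbenoid or the amide bases in place of carbonyl addition, leading to conjugated material.
- Fallback (from 2, returning at 18): copper-catalysed coupling of 2 with excess HC≡CMgBr (CuCl, THF) should give 5-methylhex-4-en-1-yne F7. Lithiation with n-BuLi and oxidation of the acetylide with LiOOt-Bu would give ynolate 17, which i-Pr3SiCl traps as 18.

**Step 1.**
- What may go wrong: incomplete or excessive alkylation and competing O-prenylation, leaving little of the 3,5-diprenyl phenol.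
- Fallback (from 1, returning at 3): bromination (Br2, AcOH) should give 3,5-dibromo-4-hydroxybenzaldehyde F8. A double α-selective Suzuki–Miyaura coupling with 4,4,5,5-tetramethyl-2-prenyl-1,3,2-dioxaborolane would then give 3, using [1,3-bis(2,6-di(pentan-3-yl)phenyl)imidazol-2-ylidene](3-chloropyridine)palladium dichloride (a divalent palladium precatalyst) and aqueous KOH in THF.

## Further compounds

F1 | step 10 | (R)-6-[diazo(triisopropylsilyl)acetyl]-2-Ar-2,3-dihydro-4H-pyran-4-one | CC(C)=CCc1cc([C@H]2CC(=O)C=C(C(=O)C(=[N+]=[N-])[Si](C(C)C)(C(C)C)C(C)C)O2)cc(CC=C(C)C)c1O[Si](C(C)C)(C(C)C)C(C)C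
F2 | step 10 | (R)-2-Ar-6-[2-oxo-1-(triisopropylsilyl)ethenyl]-2,3-dihydro-4H-pyran-4-one | CC(C)=CCc1cc([C@H]2CC(=O)C=C(C(=C=O)[Si](C(C)C)(C(C)C)C(C)C)O2)cc(CC=C(C)C)c1O[Si](C(C)C)(C(C)C)C(C)C
F3 | step 7 | (R)-2-Ar-4-oxo-2,3-dihydro-4H-pyran-6-carbonyl chloride | CC(C)=CCc1cc([C@H]2CC(=O)C=C(C(=O)Cl)O2)cc(CC=C(C)C)c1O[Si](C(C)C)(C(C)C)C(C)C
F4 | step 7 | (R)-6-acetyl-2-Ar-2,3-dihydro-4H-pyran-4-one | CC(C)=CCc1cc([C@H]2CC(=O)C=C(C(C)=O)O2)cc(CC=C(C)C)c1O[Si](C(C)C)(C(C)C)C(C)C
F5 | step 7 | (R)-2-Ar-6-(4,4,4-trifluoro-3-oxobutanoyl)-2,3-dihydro-4H-pyran-4-one | CC(C)=CCc1cc([C@H]2CC(=O)C=C(C(=O)CC(=O)C(F)(F)F)O2)cc(CC=C(C)C)c1O[Si](C(C)C)(C(C)C)C(C)C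
F6 | step 3 | (R)-1-Ar-but-3-en-1-ol | CC(C)=CCc1cc([C@H](O)CC=C)cc(CC=C(C)C)c1O[Si](C(C)C)(C(C)C)C(C)C
F7 | step 9 | 5-methylhex-4-en-1-yne | C#CCC=C(C)C
F8 | step 1 | 3,5-dibromo-4-hydroxybenzaldehyde | O=Cc1cc(Br)c(O)c(Br)c1
A1 | alternative 1 | 5,7,4'-tris(methoxymethoxy)-6,3',5'-triprenylflavone | CC(C)=CCc1cc(-c2cc(=O)c3c(OCOC)c(CC=C(C)C)c(OCOC)cc3o2)cc(CC=C(C)C)c1OCOC
A2 | alternative 1 | 2-iodo-3,5-bis(methoxymethoxy)-4-prenylphenol | COCOc1cc(O)c(I)c(OCOC)c1CC=C(C)C
A3 | alternative 1 | 5-ethynyl-2-(methoxymethoxy)-1,3-diprenylbenzene | C#Cc1cc(CC=C(C)C)c(OCOC)c(CC=C(C)C)c1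
A4 | alternative 2 | (R)-4-(tert-butyldimethylsilyloxy)-5,7-bis(methoxymethoxy)-2-[4-(methoxymethoxy)-3,5-diprenylphenyl]-6-prenyl-2H-chromene | CC(C)=CCc1cc([C@H]2C=C(O[Si](C)(C)C(C)(C)C)c3c(cc(OCOC)c(CC=C(C)C)c3OCOC)O2)cc(CC=C(C)C)c1OCOC
A5 | alternative 2 | tert-butyl-[1-[6-[(1R)-1-[4-(methoxymethoxy)-3,5-diprenylphenyl]prop-2-enoxy]-2,4-bis(methoxymethoxy)-3-prenylphenyl]ethenoxy]dimethylsilane | CC(C)=CCc1cc([C@H](Oc2cc(OCOC)c(CC=C(C)C)c(OCOC)c2C(=C)O[Si](C)(C)C(C)(C)C)C=C)cc(CC=C(C)C)c1OCOC
A6 | alternative 3 | (R)-5,7,4'-tris(tert-butyldimethylsilyloxy)-6,3',5'-triprenylflavanone | CC(C)=CCc1cc([C@H]2CC(=O)c3c(cc(O[Si](C)(C)C(C)(C)C)c(CC=C(C)C)c3O[Si](C)(C)C(C)(C)C)O2)cc(CC=C(C)C)c1O[Si](C)(C)C(C)(C)C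
A7 | alternative 3 | 2-diazo-1-[2,4-bis(tert-butyldimethylsilyloxy)-6-[[4-(tert-butyldimethylsilyloxy)-3,5-diprenylphenyl]methoxy]-3-prenylphenyl]ethanone | [N-]=[N+]=CC(=O)c1c(OCc2cc(CC=C(C)C)c(O[Si](C)(C)C(C)(C)C)c(CC=C(C)C)c2)cc(O[Si](C)(C)C(C)(C)C)c(CC=C(C)C)c1O[Si](C)(C)C(C)(C)C
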